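You get no constants for this flask, so read its rates from the earlier runs: solid X goes into solution, meets the nucleophile Z and gives the product Q.

| setting | summer | autumn | Friday's | Wednesday's | Monday's |
|---|---|---|---|---|---|
| X | 0.15 M | 0.15 M | 0.15 M | 0.15 M | 0.15 M |
| Z | 0.25 M | 0.46 M | 0.180 M | 0.270 M | 0.400 M |
| remark | run made earlier | run made earlier |  |  |  |
| time |  |  | 15 min | 15 min | 15 min |

| run | time / min | X / % | Q / % |
|---|---|---|---|
| summer | 1.50 | 85.3 | 3.7 |
| summer | 3.00 | 77.7 | 8.1 |
| summer | 5.00 | 70.8 | 13.8 |
| summer | 6.00 | 66.7 | 16.2 |
| summer | 8.00 | 61.4 | 20.5 |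
| summer | 10.0 | 54.5 | 25.0 |
| autumn | 0.833 | 89.2 | 1.8 |
| autumn | 1.33 | 84.7 | 5.8 |
| autumn | 2.00 | 80.7 | 8.2 |
| autumn | 3.00 | 74.4 | 14.1 |
| autumn | 5.00 | 62.1 | 22.2 |
| autumn | 6.00 | 57.7 | 25.7 |
| autumn | 10.0 | 35.2 | 40.7 |

(each reading ± 0.5 percentage points)

- given per volume of solution although it is solid: X
- the numbers in the tables scatter with a standard deviation of 0.5 percentage points
- at the start none of X is in solution
- what has only dissolved of X counts as not reacted

- part of the X that has reacted (what has only dissolved counts as not reacted) at the end, Friday's
- part of the X that has reacted (what has only dissolved counts as not reacted) at the end, Wednesday's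
- part of the X that has reacted (what has only dissolved counts as not reacted) at the end, Monday's
- what raising the concentration of Z from its lowest to its highest value here does to the part of the X that has reacted (what has only dissolved counts as not reacted) (changes below 5 percentage points count as none) (it rises / no change / it falls)

Call the gap whatever is neither solid X nor Q, as a share of the X charged. The autumn run shows a ladder of three rungs. Fastest, the gap opens at 0.108 min⁻¹ up to the first reading at 0.833 min, which you can read as X dissolving. Next comes Q, at 0.0424 min⁻¹ from that reading to the last, slower than that filling. Slowest, the gap goes on climbing at 0.0165 min⁻¹. That stretch starts early, so part of the climb may still be X dissolving; the rest I read as a second reacted material growing alongside Q.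

Divide the climb by the Q rate and the minutes cancel: 0.388. Call this s, the gap gained per unit of Q gained, a ratio that belongs to this stretch of the autumn run. The summer run, over a shorter stretch of Q, gives 0.446. So my estimate of the reacted part is about 1.39 times Q, on the high side by whatever share of the climb is dissolved X.

The forecast gives 27%, 37% and 50% for Friday's, Wednesday's and Monday's, and for the trend, it rises. Its ground is “So the reacted part is Q”, and here my reckoning differs. I take its numbers as Q at 15 min and multiply by 1 + s, which gives 37.5%, 51.4% and 69.4%, more than it says.

The flask gives 32.6%, 46.9% and 65.5% for Friday's, Wednesday's and Monday's; raising Z from lowest to highest: it rises, by 33 percentage points.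

    X ⇌ G, rate k1*(cs1 - [G]) while solid is left; crystals form when [G] > cs1 (solubility = 25.0 mM, k = 1.10 min⁻¹)
    Q ⇌ D (K = 0.458, k = 0.104 min⁻¹)
    J → E (k = 0.435 min⁻¹)
    G + Z → J + Q (k = 1.26 M⁻¹ min⁻¹)
    Z + J ⇌ L, settled at all times (K = 1600 M⁻¹)

Monday's flask stood at 15.0 min with Q at 48.5% and the second product D at 16.9%, a ratio at that moment of 0.348, which had been 0.243 at 7.50 min, while s from the autumn stretch is 0.388. On Monday's recipe with 0.060 M of X, a Q of 69.6% at 15.0 min times 1.39 gives 96.6%, and that flask stands at 98.9% reacted.

(The numbers in the tables were generated by integration with constants of no real substance; scatter was added.)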